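**Retrosynthetic overview** (spiro[5.5]undecane numbering: ring B = C1–C5 plus spiro C6, with C2 = CHBr and C3 = C(OH)CH3; ring A = C6–C11, with C7 = CMe2, C8 = CHBr, C11 = C=CH2)
- Enabling feature: in ring B the carbinol carbon C3 lies para to the spiro carbon C6, and the trans C2–Br/C3–O pair is flanked by the CH2 groups C1 and C4. This is the retron of a "para" Diels–Alder adduct of a 2-substituted butadiene (C1=C6–C5=C4, C6 still sp2) with (E)-3-bromo-2-methylpropenal (C2=C3, CHO standing in for OH).
- Ring B first (key step): the cycloaddition makes C1–C2 and C3–C4 and sets C2 and C3 (trans from the E geometry, absolute sense from the catalyst); a Baeyer–Villiger oxidation then turns C3–CHO into C3–O.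
- Ring A second: HAT-initiated radical cyclisation of the C5=C6 alkene onto a C11 aldehyde makes C6–C11 and the spiro centre, anti to C2–Br.
- Endgame: C11 ketone to methylidene, C8–OH to C8–Br with inversion, formate removal.
- Fragments: diene from 4-(silyloxy)butanal and 3-chloro-3-methylbut-1-yne (Barbier addition, oxidation, CBS reduction to set C8, ethylene enyne metathesis); dienophile from propargyl alcohol.

Key step: step 8

Assumption: the (S)-oxazaborolidinium catalyst is taken to shield the bound enal as it does for other 2-substituted acroleins and so to give (1S,6R)-13; if the sense is the opposite, the (R)-catalyst is used and nothing else changes.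

Step 1
Reactants: 1 4-[(tert-butyldimethylsilyl)oxy]butanal; 2 3-chloro-3-methylbut-1-yne
Product: 4 rac-7-[(tert-butyldimethylsilyl)oxy]-3,3-dimethylhept-1-yn-4-ol, via (3-methylbuta-1,2-dien-1-yl)zinc chloride 3 (not isolated)
Conditions: zinc dust, THF, 0 °C to rt; aq NH4Cl
Reagents that add atoms: none
Why: Zinc Barbier propargylation, in which the allenylzinc 3 should add through a cyclic SE2' transition state at its gem-dimethyl carbon to give the homopropargylic alcohol with the quaternary carbon (racemic; the stereocentre is erased in step 2).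

Step 2
Reactants: 4 rac-7-[(tert-butyldimethylsilyl)oxy]-3,3-dimethylhept-1-yn-4-ol
Product: 5 7-[(tert-butyldimethylsilyl)oxy]-3,3-dimethylhept-1-yn-4-one
Conditions: Dess–Martin periodinane, CH2Cl2, rt
Reagents that add atoms: none
Why: Dess–Martin oxidation of a secondary alcohol, to which the terminal alkyne and the silyl ether are inert.

Step 3
Reactants: 5 7-[(tert-butyldimethylsilyl)oxy]-3,3-dimethylhept-1-yn-4-one
Product: 6 (4R)-7-[(tert-butyldimethylsilyl)oxy]-3,3-dimethylhept-1-yn-4-ol
Conditions: (S)-1-methyl-3,3-diphenyltetrahydro-1H,3H-pyrrolo[1,2-c][1,3,2]oxazaborole (20 mol%), catecholborane, toluene, −78 °C; then H2O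
Reagents that add atoms: none
Why: Corey–Bakshi–Shibata reduction, in which the (S)-catalyst should deliver hydride to the face that keeps the large quaternary propargylic group away from the B-methyl group and so give the (R)-alcohol, while catecholborane at −78 °C does not hydroborate the alkyne.

Step 4
Reactants: 6 (4R)-7-[(tert-butyldimethylsilyl)oxy]-3,3-dimethylhept-1-yn-4-ol
Product: 7 (4R)-4,7-bis[(tert-butyldimethylsilyl)oxy]-3,3-dimethylhept-1-yne
Conditions: TBSOTf, 2,6-lutidine, CH2Cl2, 0 °C
Reagents that add atoms: tert-butyldimethylsilyl trifluoromethanesulfonate, CC(C)(C)[Si](C)(C)OS(=O)(=O)C(F)(F)F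
Why: Silylation of a hindered secondary alcohol with the silyl triflate, which leaves the C–O bond and hence the configuration untouched and gives an ether with no easily abstracted hydrogen near the later radical site.

Step 5
Reactants: 7 (4R)-4,7-bis[(tert-butyldimethylsilyl)oxy]-3,3-dimethylhept-1-yne
Product: 8 (4R)-1,4-bis[(tert-butyldimethylsilyl)oxy]-5,5-dimethyl-6-methylideneoct-7-ene
Conditions: ethylene (1 atm), second-generation Grubbs catalyst RuCl2(=CHPh)(PCy3)(H2IMes) (5 mol%), toluene, 80 °C
Reagents that add atoms: ethylene, C=C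
Why: Ethylene–alkyne cross enyne metathesis should convert the terminal alkyne into the 2-substituted buta-1,3-diene without touching the stereocentre.

Step 6
Reactants: 9 prop-2-yn-1-ol
Product: 11 (2E)-3-bromo-2-methylprop-2-en-1-ol, via [(E)-3-(dimethylalumanyl)-2-methylprop-2-enoxy]dimethylalumane 10 (not isolated)
Conditions: Me3Al (3 equiv), Cp2ZrCl2 (25 mol%), CH2Cl2, 0 °C to rt; then NBS, THF, −30 to 0 °C; aq HCl
Reagents that add atoms: trimethylaluminium, C[Al](C)C; N-bromosuccinimide, O=C1CCC(=O)N1Br
Why: Zirconium-catalysed Negishi carboalumination adds methyl and aluminium syn across the alkyne with aluminium at the terminus, and bromodealumination with retention then fixes the E geometry.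

Step 7
Reactants: 11 (2E)-3-bromo-2-methylprop-2-en-1-ol
Product: 12 (2E)-3-bromo-2-methylprop-2-enal
Conditions: activated MnO2, CH2Cl2, rt
Reagents that add atoms: none
Why: Allylic alcohol oxidation with MnO2 should stop at the enal and leave the vinyl bromide geometry unchanged.

Step 8
Reactants: 8 (4R)-1,4-bis[(tert-butyldimethylsilyl)oxy]-5,5-dimethyl-6-methylideneoct-7-ene; 12 (2E)-3-bromo-2-methylprop-2-enal
Product: 13 (1S,6R)-4-{(3R)-3,6-bis[(tert-butyldimethylsilyl)oxy]-2-methylhexan-2-yl}-6-bromo-1-methylcyclohex-3-ene-1-carbaldehyde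
Conditions: (S)-3,3-diphenyl-1-(2-methylphenyl)tetrahydro-1H,3H-pyrrolo[1,2-c][1,3,2]oxazaborole (20 mol%), Tf2NH (18 mol%), 12 (1.5 equiv), CH2Cl2, −78 to −40 °C
Reagents that add atoms: none
Why: Lewis-acid-catalysed Diels–Alder reaction in which the protonated oxazaborolidine binds enal 12 (B–O=C coordination plus a formyl C–H···O contact) and the s-cis diene 8 adds in a concerted, asynchronous [4+2] process; the closest known reaction type is the oxazaborolidinium-catalysed cycloaddition of 2-substituted acroleins (2-methylacrolein, 2-bromoacrolein, tiglic aldehyde) with 2-substituted butadienes. Ring B is closed by an intermolecular suprafacial–suprafacial cycloaddition that makes the C1–C2 and C3–C4 bonds together. The trans relation of C2–Br and the C3 formyl group follows from the E geometry of 12 (stereospecific syn addition), and their absolute configuration from the catalyst, which shields one face of the bound enal. The selectivity the step needs is the "para" regiochemistry (formyl-bearing C3 opposite the substituted diene carbon C6), secured by the largest HOMO coefficient at C1 of the 2-alkyl diene meeting the β-carbon C2 of the activated enal, while the bulky tert-alkyl group also holds the diene s-cis. The diene carries no terminal substituent, so no endo/exo question arises.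

Step 9
Reactants: 13 (1S,6R)-4-{(3R)-3,6-bis[(tert-butyldimethylsilyl)oxy]-2-methylhexan-2-yl}-6-bromo-1-methylcyclohex-3-ene-1-carbaldehyde
Product: 14 (1R,6R)-4-{(3R)-3,6-bis[(tert-butyldimethylsilyl)oxy]-2-methylhexan-2-yl}-6-bromo-1-methylcyclohex-3-en-1-yl formate
Conditions: Me3SiOOSiMe3 (1.5 equiv), Me3SiOTf (10 mol%), CH2Cl2, −78 to −40 °C
Reagents that add atoms: bis(trimethylsilyl) peroxide, C[Si](C)(C)OO[Si](C)(C)C
Why: Baeyer–Villiger oxidation (Criegee rearrangement) of an α-quaternary aldehyde under silyl peroxide/silyl triflate conditions, which do not epoxidise C=C bonds, so the tertiary ring carbon should migrate to oxygen with retention and give the formate of the tertiary alcohol.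

Step 10
Reactants: 14 (1R,6R)-4-{(3R)-3,6-bis[(tert-butyldimethylsilyl)oxy]-2-methylhexan-2-yl}-6-bromo-1-methylcyclohex-3-en-1-yl formate
Product: 15 (1R,6R)-6-bromo-4-{(3R)-3-[(tert-butyldimethylsilyl)oxy]-6-hydroxy-2-methylhexan-2-yl}-1-methylcyclohex-3-en-1-yl formate
Conditions: HF·pyridine, pyridine, THF, 0 °C
Reagents that add atoms: none
Why: Fluoride desilylation, in which the unhindered primary silyl ether is cleaved far faster than the neopentyl-type secondary one under buffered conditions that the formate should survive.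

Step 11
Reactants: 15 (1R,6R)-6-bromo-4-{(3R)-3-[(tert-butyldimethylsilyl)oxy]-6-hydroxy-2-methylhexan-2-yl}-1-methylcyclohex-3-en-1-yl formate
Product: 16 (1R,6R)-6-bromo-4-{(3R)-3-[(tert-butyldimethylsilyl)oxy]-2-methyl-6-oxohexan-2-yl}-1-methylcyclohex-3-en-1-yl formate
Conditions: Dess–Martin periodinane, CH2Cl2, rt
Reagents that add atoms: none
Why: Dess–Martin oxidation of the primary alcohol to the aldehyde under neutral conditions that spare the formate, the bromide and the alkene.

Step 12
Reactants: 16 (1R,6R)-6-bromo-4-{(3R)-3-[(tert-butyldimethylsilyl)oxy]-2-methyl-6-oxohexan-2-yl}-1-methylcyclohex-3-en-1-yl formate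
Product: 17 (2R,3R,6S,8R,11RS)-2-bromo-8-[(tert-butyldimethylsilyl)oxy]-11-hydroxy-3,7,7-trimethylspiro[5.5]undecan-3-yl formate
Conditions: Fe(acac)3 (50 mol%), PhSi(Oi-Pr)H2 (2.5 equiv), i-PrOH/THF, rt, degassed
Reagents that add atoms: none
Why: HAT-initiated reductive alkene–carbonyl radical cyclisation (Mukaiyama-type metal hydride hydrogen atom transfer), in which H is delivered to C5, the tertiary C6 radical adds 6-exo to the aldehyde, and the new C6–C11 bond should form on the ring B face opposite the 1,3-related C2–Br bond (axial attack with the tert-alkyl branch equatorial), which sets the spiro centre; the C11 carbinol epimers are of no consequence.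

Step 13
Reactants: 17 (2R,3R,6S,8R,11RS)-2-bromo-8-[(tert-butyldimethylsilyl)oxy]-11-hydroxy-3,7,7-trimethylspiro[5.5]undecan-3-yl formate
Product: 18 (2R,3R,6S,8R)-2-bromo-8-[(tert-butyldimethylsilyl)oxy]-3,7,7-trimethyl-11-oxospiro[5.5]undecan-3-yl formate
Conditions: Dess–Martin periodinane, CH2Cl2, rt
Reagents that add atoms: none
Why: Dess–Martin oxidation of the hindered secondary alcohol removes the C11 stereocentre and leaves the tertiary formate untouched.

Step 14
Reactants: 18 (2R,3R,6S,8R)-2-bromo-8-[(tert-butyldimethylsilyl)oxy]-3,7,7-trimethyl-11-oxospiro[5.5]undecan-3-yl formate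
Product: 19 (2R,3R,6R,8R)-2-bromo-8-[(tert-butyldimethylsilyl)oxy]-3,7,7-trimethyl-11-methylidenespiro[5.5]undecan-3-yl formate
Conditions: Zn/CH2Br2/TiCl4 (Lombardo reagent, pre-formed in THF at 5 °C), CH2Cl2, 0 °C to rt
Reagents that add atoms: dibromomethane, BrCBr
Why: Lombardo–Takai methylenation with a non-basic gem-dimetallic titanium reagent, which suits hindered ketones, does not attack formates and avoids the base-induced elimination that an ylide could cause next to the C2 bromide.

Step 15
Reactants: 19 (2R,3R,6R,8R)-2-bromo-8-[(tert-butyldimethylsilyl)oxy]-3,7,7-trimethyl-11-methylidenespiro[5.5]undecan-3-yl formate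
Product: 20 (2R,3R,6R,8R)-2-bromo-8-hydroxy-3,7,7-trimethyl-11-methylidenespiro[5.5]undecan-3-yl formate
Conditions: HF·pyridine, THF, rt to 40 °C
Reagents that add atoms: none
Why: Fluoride desilylation of the hindered secondary silyl ether under forcing but non-basic conditions, to which the formate, the alkene and the bromide should be inert.

Step 16
Reactants: 20 (2R,3R,6R,8R)-2-bromo-8-hydroxy-3,7,7-trimethyl-11-methylidenespiro[5.5]undecan-3-yl formate
Product: 21 (2R,3R,6R,8S)-2,8-dibromo-3,7,7-trimethyl-11-methylidenespiro[5.5]undecan-3-yl formate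
Conditions: CBr4, P(n-Oct)3, toluene, 70 °C
Reagents that add atoms: tetrabromomethane, BrC(Br)(Br)Br
Why: Appel bromination, in which bromide displaces the oxyphosphonium group of the neopentyl-type secondary alcohol in an SN2 step with inversion (axial C–O to equatorial C–Br), a conversion with precedent on bromo-gem-dimethylcyclohexanes when a trialkylphosphine is used, while the tertiary oxygen stays masked as the formate.

Step 17
Reactants: 21 (2R,3R,6R,8S)-2,8-dibromo-3,7,7-trimethyl-11-methylidenespiro[5.5]undecan-3-yl formate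
Product: 22 (2R,3R,6R,8S)-2,8-dibromo-3,7,7-trimethyl-11-methylidenespiro[5.5]undecan-3-ol
Conditions: KHCO3, MeOH, 0 °C to rt
Reagents that add atoms: none
Why: Mild transesterification of the formate with methanol, under a base too weak to close the trans-bromohydrin to an epoxide and with no stereocentre touched.

**Compound list**
1 | 4-[(tert-butyldimethylsilyl)oxy]butanal | O=CCCCO[Si](C)(C)C(C)(C)C | starting material
2 | 3-chloro-3-methylbut-1-yne | C#CC(C)(C)Cl | starting material
3 | (3-methylbuta-1,2-dien-1-yl)zinc chloride | CC(C)=C=C[Zn]Cl | intermediate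
4 | rac-7-[(tert-butyldimethylsilyl)oxy]-3,3-dimethylhept-1-yn-4-ol | C#CC(C)(C)C(O)CCCO[Si](C)(C)C(C)(C)C | intermediate
5 | 7-[(tert-butyldimethylsilyl)oxy]-3,3-dimethylhept-1-yn-4-one | C#CC(C)(C)C(=O)CCCO[Si](C)(C)C(C)(C)C | intermediate
6 | (4R)-7-[(tert-butyldimethylsilyl)oxy]-3,3-dimethylhept-1-yn-4-ol | C#CC(C)(C)[C@H](O)CCCO[Si](C)(C)C(C)(C)C | intermediate
7 | (4R)-4,7-bis[(tert-butyldimethylsilyl)oxy]-3,3-dimethylhept-1-yne | C#CC(C)(C)[C@H](O[Si](C)(C)C(C)(C)C)CCCO[Si](C)(C)C(C)(C)C | intermediate
8 | (4R)-1,4-bis[(tert-butyldimethylsilyl)oxy]-5,5-dimethyl-6-methylideneoct-7-ene | C=CC(=C)C(C)(C)[C@H](O[Si](C)(C)C(C)(C)C)CCCO[Si](C)(C)C(C)(C)C | intermediate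
9 | prop-2-yn-1-ol | C#CCO | starting material
10 | [(E)-3-(dimethylalumanyl)-2-methylprop-2-enoxy]dimethylalumane | C[Al](C)OC/C(C)=C/[Al](C)C | intermediate
11 | (2E)-3-bromo-2-methylprop-2-en-1-ol | OC/C(C)=C/Br | intermediate
12 | (2E)-3-bromo-2-methylprop-2-enal | O=C/C(C)=C/Br | intermediate
13 | (1S,6R)-4-{(3R)-3,6-bis[(tert-butyldimethylsilyl)oxy]-2-methylhexan-2-yl}-6-bromo-1-methylcyclohex-3-ene-1-carbaldehyde | O=C[C@]1(C)CC=C(C(C)(C)[C@H](O[Si](C)(C)C(C)(C)C)CCCO[Si](C)(C)C(C)(C)C)C[C@H]1Br | intermediate
14 | (1R,6R)-4-{(3R)-3,6-bis[(tert-butyldimethylsilyl)oxy]-2-methylhexan-2-yl}-6-bromo-1-methylcyclohex-3-en-1-yl formate | O=CO[C@]1(C)CC=C(C(C)(C)[C@H](O[Si](C)(C)C(C)(C)C)CCCO[Si](C)(C)C(C)(C)C)C[C@H]1Br | intermediate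
15 | (1R,6R)-6-bromo-4-{(3R)-3-[(tert-butyldimethylsilyl)oxy]-6-hydroxy-2-methylhexan-2-yl}-1-methylcyclohex-3-en-1-yl formate | O=CO[C@]1(C)CC=C(C(C)(C)[C@H](O[Si](C)(C)C(C)(C)C)CCCO)C[C@H]1Br | intermediate
16 | (1R,6R)-6-bromo-4-{(3R)-3-[(tert-butyldimethylsilyl)oxy]-2-methyl-6-oxohexan-2-yl}-1-methylcyclohex-3-en-1-yl formate | O=CO[C@]1(C)CC=C(C(C)(C)[C@H](O[Si](C)(C)C(C)(C)C)CCC=O)C[C@H]1Br | intermediate
17 | (2R,3R,6S,8R,11RS)-2-bromo-8-[(tert-butyldimethylsilyl)oxy]-11-hydroxy-3,7,7-trimethylspiro[5.5]undecan-3-yl formate | OC1CC[C@@H](O[Si](C)(C)C(C)(C)C)C(C)(C)[C@@]12CC[C@@](C)(OC=O)[C@H](Br)C2 | intermediate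
18 | (2R,3R,6S,8R)-2-bromo-8-[(tert-butyldimethylsilyl)oxy]-3,7,7-trimethyl-11-oxospiro[5.5]undecan-3-yl formate | O=C1CC[C@@H](O[Si](C)(C)C(C)(C)C)C(C)(C)[C@@]12CC[C@@](C)(OC=O)[C@H](Br)C2 | intermediate
19 | (2R,3R,6R,8R)-2-bromo-8-[(tert-butyldimethylsilyl)oxy]-3,7,7-trimethyl-11-methylidenespiro[5.5]undecan-3-yl formate | C=C1CC[C@@H](O[Si](C)(C)C(C)(C)C)C(C)(C)[C@@]12CC[C@@](C)(OC=O)[C@H](Br)C2 | intermediate
20 | (2R,3R,6R,8R)-2-bromo-8-hydroxy-3,7,7-trimethyl-11-methylidenespiro[5.5]undecan-3-yl formate | C=C1CC[C@@H](O)C(C)(C)[C@@]12CC[C@@](C)(OC=O)[C@H](Br)C2 | intermediate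
21 | (2R,3R,6R,8S)-2,8-dibromo-3,7,7-trimethyl-11-methylidenespiro[5.5]undecan-3-yl formate | C=C1CC[C@H](Br)C(C)(C)[C@@]12CC[C@@](C)(OC=O)[C@H](Br)C2 | intermediate
22 | (2R,3R,6R,8S)-2,8-dibromo-3,7,7-trimethyl-11-methylidenespiro[5.5]undecan-3-ol | C=C1CC[C@H](Br)C(C)(C)[C@@]12CC[C@@](C)(O)[C@H](Br)C2 | target

**Step count and risks**
Total step count: 17. Longest linear sequence: 15 (steps 1–5 and 8–17).

Steps most likely to fail:

1. Step 12 (radical spirocyclisation). The addition of the tertiary C6 radical to the aldehyde is reversible (ring-opening of the alkoxy radical) and competes with plain reduction of the radical, and the facial selectivity at C6 may be incomplete. The fallback replaces the radical addition by a polar one: from 16, a cobalt–salen hydrogen-atom-transfer catalyst, [N,N'-bis(3,5-di-tert-butylsalicylidene)-1,2-cyclohexanediaminato]cobalt, is used with CrCl3 and PhSi(Oi-Pr)H2. The C6 radical should then be captured by divalent chromium formed in the flask, and the resulting organochromium should add irreversibly to the aldehyde through a closed transition state (Nozaki–Hiyama–Kishi-type addition starting from an olefin). This path returns to the route at 17 and makes no new compound (F0).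

2. Step 9 (Baeyer–Villiger oxidation). Conversion may stall, or the silyl ethers may be lost under the Lewis-acidic silyl peroxide conditions, and any ordinary peracid would also epoxidise the ring alkene. The fallback accepts the epoxidation and undoes it: from 13, excess mCPBA in CH2Cl2 should carry out the Baeyer–Villiger oxidation and the epoxidation together to give the epoxy formate (1R,6R)-4-{(3R)-3,6-bis[(tert-butyldimethylsilyl)oxy]-2-methylhexan-2-yl}-6-bromo-3,4-epoxy-1-methylcyclohexyl formate F1 as an epoxide mixture. Stereospecific deoxygenation with catalytic MeReO3 and PPh3 should then restore the alkene, and the path returns to the route at 14.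

3. Step 16 (Appel bromination). The SN2 displacement at the neopentyl-type carbon is slow, so elimination or a 1,2-methyl shift from the oxyphosphonium intermediate may take over. The fallback separates activation from displacement: from 20, Tf2O and pyridine in CH2Cl2 at −20 °C should give the triflate (2R,3R,6R,8R)-2-bromo-3,7,7-trimethyl-11-methylidene-8-[(trifluoromethylsulfonyl)oxy]spiro[5.5]undecan-3-yl formate F2. LiBr in DMF at rt should then displace it with inversion, and the path returns to the route at 21.

Further compounds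
F0 | step 12 | none | none
F1 | step 9 | (1R,6R)-4-{(3R)-3,6-bis[(tert-butyldimethylsilyl)oxy]-2-methylhexan-2-yl}-6-bromo-3,4-epoxy-1-methylcyclohexyl formate | O=CO[C@]1(C)CC2OC2(C(C)(C)[C@H](O[Si](C)(C)C(C)(C)C)CCCO[Si](C)(C)C(C)(C)C)C[C@H]1Br
F2 | step 16 | (2R,3R,6R,8R)-2-bromo-3,7,7-trimethyl-11-methylidene-8-[(trifluoromethylsulfonyl)oxy]spiro[5.5]undecan-3-yl formate | C=C1CC[C@@H](OS(=O)(=O)C(F)(F)F)C(C)(C)[C@@]12CC[C@@](C)(OC=O)[C@H](Br)C2
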